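There were 4 questions about autumn and dusk, and I meant to answer them with a single count: how many turns each catalyst makes in the time.

| flask | starting material | coupling partner | free catalyst | remark | time |
|---|---|---|---|---|---|
| west | 0.018 M | 0.018 M | 12 µM | run made earlier |  |
| south | 0.018 M | 0.018 M | 9 µM | run made earlier |  |
| autumn | 0.018 M | 0.0180 M | 18 µM |  | 2.5 min |
| dusk | 0.018 M | 0.0230 M | 18 µM |  | 2.5 min |

1. which of these there is most of at the end, counted by the starting material in it, autumn (starting material / catalyst intermediate B / catalyst intermediate A / target)
2. which of these there is most of at the end, counted by the starting material in it, dusk (starting material / catalyst intermediate B / catalyst intermediate A / target)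
3. how much there is at the end of the one of these that leads, in percent of the starting material charged: autumn
4. how much there is at the end of the one of these that leads, in percent of the starting material charged: dusk

| run | time / s | catalyst intermediate B / % | target / % | starting material / % | catalyst intermediate A / % |
|---|---|---|---|---|---|
| west | 10.0 | 0.3 | 4.1 | 95.8 | 0.4 |
| west | 15.0 | 0 | 5.7 | 94.3 | 0 |
| west | 25.0 | 0 | 10.3 | 90.2 | 0.2 |
| west | 40.0 | 0 | 15.5 | 84.5 | 0 |
| west | 50.0 | 0 | 18.3 | 81.2 | 0.4 |
| west | 80.0 | 0 | 28.4 | 72.0 | 0 |
| west | 90.0 | 0.4 | 31.2 | 68.8 | 0.1 |
| south | 10.0 | 0.2 | 2.1 | 97.1 | 0 |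
| south | 12.0 | 0.1 | 3.5 | 96.5 | 0.2 |
| south | 15.0 | 0 | 4.8 | 95.3 | 0.1 |
| south | 25.0 | 0 | 7.7 | 92.4 | 0.5 |
| south | 40.0 | 0 | 11.6 | 88.1 | 0 |
| south | 60.0 | 0 | 17.3 | 82.8 | 0.1 |
| south | 90.0 | 0.1 | 24.5 | 76.0 | 0 |

(each reading ± 0.3 percentage points)

- steps under discussion: 2 coupling partner -> homo dimer; starting material + free catalyst -> catalyst intermediate A; coupling partner + catalyst intermediate A -> catalyst intermediate B; catalyst intermediate C -> free catalyst + target; catalyst intermediate B <-> by-product + catalyst intermediate C

I read the last rows of the two tables against each other. At 90.0 s the west run held 31.2% target from 12 µM of free catalyst, or 468 turns per catalyst charged. The south run held 24.5% from 9 µM, or 490 turns. So a catalyst turned about equally often in both runs, slightly more in south, where more starting material remained.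

Turns slow as starting material falls, so I took the logarithm of charged over remaining starting material, read from the target, and divided it by [free catalyst] charged and by time. West gave 346 M⁻¹ s⁻¹ and south 347 M⁻¹ s⁻¹. I kept their mean, 347 M⁻¹ s⁻¹, as the turnover constant κ.

For autumn this left 39.2% starting material and gave 60.8% target, 608 turns of the 1000 the charge allows. So in my reckoning target led starting material, 60.8% against 39.2%, and catalyst intermediates A and B, which together hold no more than the catalyst charged, 0.100% of the starting material, stood far below both. Both runs charged [coupling partner] at 0.018 M, so they gave no κ for dusk, and I carried the same figure there with less trust.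

The forecast also named target for both flasks, with 59.5% for autumn and 60% for dusk, a little below my figure, on the ground that "The coupling partner shows no kinetic effect so far".

    2 coupling partner → homo dimer (k = 0.0330 M⁻¹ s⁻¹)
    starting material + free catalyst → catalyst intermediate A (k = 1100 M⁻¹ s⁻¹)
    coupling partner + catalyst intermediate A → catalyst intermediate B (k = 780 M⁻¹ s⁻¹)
    catalyst intermediate C → free catalyst + target (k = 55.0 s⁻¹)
    catalyst intermediate B ⇌ by-product + catalyst intermediate C (K = 0.0500 M, k = 47.0 s⁻¹)

The flask gave target leading in both, 61.8% in autumn and 69.0% in dusk, 9 percentage points above the forecast. Read back, κ was 357 M⁻¹ s⁻¹ in autumn and 434 M⁻¹ s⁻¹ in dusk, higher. At 2.50 min autumn's resting state was catalyst intermediate A, 56.5% of the catalyst charged against 32.7% free, while dusk held 42.6% as catalyst intermediate A against 45.2% free. For the neighbour like dusk with 4.5 × 10⁻⁶ M of free catalyst, dusk's κ gives 25.4% target. The computed flask gave 22.6%, slightly less.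

The readings come from a simulation for an exercise; scatter was added.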